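## Structural features

Agastinol is a lignan ester built on one tetrahydrofuran ring (O1, C2, C3, C4, C5). C2 carries a 4-hydroxy-3-methoxyphenyl group, C3 carries a CH2O arm (C9) esterified with 4-hydroxybenzoic acid, C4 carries a 4-hydroxy-3-methoxybenzyl arm (C7' and its arene), and C5 is an unsubstituted CH2. The three ring stereocentres are contiguous and have the configuration (2R,3S,4S): the C2 aryl group is trans to C9, and C9 is cis to C7'. The C2–O1 bond is a benzylic ether para to an oxygen substituent, so acid can ionise it (epimerisation at C2, Friedel–Crafts closure onto the other arene) and hydrogenation can cleave it. There are also three free phenols and an ester that excludes strong base and hydride late in the route. The real difficulty is the cis relation of the arms on C3 and C4, the less stable arrangement, which has to be made kinetically, together with an end game that removes every auxiliary group without opening C2–O1. The plan uses the fact that C9 and C7' lie on the same face on neighbouring ring atoms: an oxygen placed temporarily on C7' is joined through silicon to C9, the C3–C9 bond is formed inside a six-membered ring fused cis to the tetrahydrofuran, and that ring fusion also fixes C4.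

## Logic of the disconnections

18 to 17: the three phenolic O–H bonds are traced back to O–benzyl bonds. Free phenols would interfere with the alkoxide, organochromium and tin hydride steps, and one common ether allows a single neutral release at the end. The skeleton is unchanged. The forward step must be mild enough to leave the C2–O1 benzylic ether and the ester alone.

17 to 16: the C7'–H bond is traced back to C7'–OH. This oxygen anchors the tether and is not part of the target. The forward reduction must remove an exocyclic benzylic hydroxyl while a ring benzylic ether on an equally electron-rich arene stays closed and C4 keeps its configuration. For that reason the deoxygenation is a step of its own and is not left to the final hydrogenolysis.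

16 to 14 and 15: the acyl C–O9 bond is cut. The third arene leaves as 15 and a diol remains. The forward acylation must take the primary C9 hydroxyl and leave the hindered secondary C7' hydroxyl.

14 to 13: the C9–O bond and the O–H bond at C7' are traced back to C9–Si and O–Si bonds of one SiMe2 unit. A 1,4-diol with this spacing is the oxidation product of a six-membered cyclic siloxane, so one temporary atom accounts for both oxygens. The forward step needs a C–Si oxidation that leaves C3 and the electron-rich arenes untouched.

13 to 12: the C3–C9 bond is cut and the hydrogen on C4 is removed. This is the strategic cut: one ring and two stereocentres disappear, leaving a flat 2,5-dihydrofuran with C2 as its only ring stereocentre. The forward step must send the C9 radical to C3 and not to C4, on the face away from the C2 aryl group, and must finish with a hydrogen transfer that makes the ring fusion cis.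

12 to 10 and 11: the Si–O bond is cut. 11 supplies C9 and the radical precursor. The demand is a mild silylation of an acid-sensitive allylic benzylic alcohol.

10 to 9: the C3=C4 double bond is cut. The ring opens to a diene ether in which C3 and C4 belong to separate alkene units. The forward metathesis must form a trisubstituted ring alkene next to a free hydroxyl without moving the double bond toward the doubly activated C2–H.

9 to 7 and 1 (through 8): the C4–C7' bond is cut between the alkene carbon and the carbinol carbon. The second aryl unit returns to 1 and a 2-bromoallyl ether remains. The forward step needs an alkenyl metal that adds to an aldehyde but is too weakly basic to disturb the allylic benzylic ether; the new carbinol centre need not be controlled.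

7 to 5 and 6: the O1–C5 bond is cut. The unit C5–C4(=CH2) comes from 6. The demand is O-alkylation without loss of configuration at the carbinol carbon of 5.

5 to 4 to 3: the configuration at C2 is traced back to a racemate. The acyl C–O bond of 4 is cut to give 5, and 4 is the enantiomer selected from 3 by an enzyme. No skeletal bond changes. High enantioselection is required because C2 later controls C3 and C4.

3 to 1 and 2: the C2–C3 bond is cut. 1 is then the common source of both guaiacyl units, and 2 supplies C3 and the carbon later lost as ethene.

## Other disconnections considered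

Alternative 1: The cut is at C4–C7' and C2–C3 in one three-component operation on the chiral butenolide (5S)-5-(menthyloxy)furan-2(5H)-one A1. In the forward step the dithiane 2-[4-(benzyloxy)-3-methoxyphenyl]-1,3-dithiane A2, after lithiation, adds to the β-carbon of A1 on the face away from the acetal substituent, and the lactone enolate is trapped by 1 to give the trans,trans lactone A3.
- In favour: the whole carbon skeleton is assembled in one step, C3 and C4 are set in absolute terms by a removable auxiliary, and no resolution is needed. The trans relation on the lactone becomes the cis relation of C9 and C7' once the ring is re-formed through C2 and C5.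
- Against it here: C2 is made last, by acid-mediated closure through a benzylic cation, which is the ionisation the target is sensitive to. Nickel desulfurisation must spare benzyl ethers and a benzylic hydroxyl. The required enantiomeric series needs the auxiliary from the less common menthol enantiomer.
- Comparison: on structure it builds C3/C4 on a ring that is later exchanged, whereas the chosen plan works on the final ring. On mechanism it is anionic and auxiliary-controlled, which is equal or better in predictability at C3/C4, while the chosen plan is better at C2, which is fixed early and never passes through a cation. On step economy alternative 1 is the better, by roughly four steps.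

Alternative 2: The cut is at C4–C5, the ring bond next to oxygen. In the forward step a Lewis acid (TiCl4) ionises the methoxymethyl ether A4 of an anti homopropargylic alcohol, the aryl alkyne attacks the O1=C5 oxocarbenium ion through C4, and chloride captures the aryl-stabilised vinyl cation at C7' to give the chloroalkylidene tetrahydrofuran A5.
- In favour: ring and C4–C5 bond form together from an acyclic precursor whose C2/C3 relation comes from anti-selective propargylation. C7' arrives without an oxygen to delete. No tin is used. The sulfonate on the C2 arene tempers ionisation of C2–O1.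
- Against it here: C4 is left to a later hydrogenation of a fully substituted chloroalkene, with C–Cl hydrogenolysis and face selectivity decided on a monocycle. The sulfonate differs from the other phenol protections and its removal calls for conditions that threaten the 4-hydroxybenzoate, which costs protecting-group steps. The cationic step runs against the acid sensitivity of the benzylic ether.
- Comparison: on structure the chosen plan sets C3 and C4 together inside a rigid bicycle, which is more secure than an intermolecular hydrogenation. On mechanism the radical closure is neutral where alternative 2 is strongly Lewis acidic. On step economy the two are about equal, and alternative 2 is the better in needing no separate deoxygenation at C7' and no stoichiometric tin.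

Alternative 3: The cut is at C3–C9 and at C4–C7' (as a double bond) on the enantiopure butenolide (5R)-5-[4-(benzyloxy)-3-methoxyphenyl]furan-2(5H)-one A6. In the forward step a silylmethyl copper reagent adds to the β-carbon of A6 anti to the γ-aryl group, the enolate is trapped by 1, and sulfonylation–elimination in the same flask gives the E arylidene lactone A7.
- In favour: two skeletal bonds form in one step. The C2/C3 trans relation rests on simple 1,2-induction. C7' is at the alkene level, so nothing has to be deoxygenated. A6 could come from 5 by acryloylation and metathesis.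
- Against it here: the lactone carbonyl at C5 must be taken down to CH2 next to the benzylic C2–O bond. C4 is set by hydrogenation and, while the carbonyl remains, is epimerisable toward the more stable trans isomer. The γ-hydrogen of A6 is acidic, so C2 is at risk under the basic conditions of the key step.
- Comparison: on structure both plans hang C9 on C3 as a silicon-masked hydroxymethyl group. On mechanism both rely on attack at C3 anti to the C2 aryl group and are equal there; the chosen plan is better at C4 (intramolecular, ring-fused, not epimerisable) and at keeping C2 configurationally safe. On step economy alternative 3 is equal or slightly better and avoids tin.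

Key step: step 8

Remark on the chemistry: the carbinol carbon C7' is not controlled; 9, 10, 12, 13, 14 and 16 are carried as mixtures of the two C7' epimers and their SMILES leave this centre open.

## Route

Step 1
Reactants: 1 O-benzylvanillin (4-(benzyloxy)-3-methoxybenzaldehyde); 2 vinylmagnesium bromide
Product: 3 rac-1-[4-(benzyloxy)-3-methoxyphenyl]prop-2-en-1-ol
Conditions: THF, 0 °C; aq. NH4Cl
Reagents that add atoms: none
Why: 1,2-addition of a vinyl Grignard reagent to an aromatic aldehyde forms the C2–C3 bond and the racemic carbinol that becomes C2; the buffered quench avoids acid, which would ionise the electron-rich allylic benzylic alcohol.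

Step 2
Reactants: 3 rac-1-[4-(benzyloxy)-3-methoxyphenyl]prop-2-en-1-ol
Product: 4 (1R)-1-[4-(benzyloxy)-3-methoxyphenyl]prop-2-en-1-yl acetate
Conditions: immobilised Candida antarctica lipase B, vinyl acetate, MTBE, 30 °C, stopped near half conversion
Reagents that add atoms: vinyl acetate, C=COC(C)=O
Why: lipase-catalysed kinetic resolution by enantioselective acyl transfer; with the arene as the large and vinyl as the medium substituent the enzyme should acylate the R alcohol and leave the S alcohol, and vinyl acetate makes the transfer irreversible. The R acetate has the configuration needed at C2.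

Step 3
Reactants: 4 (1R)-1-[4-(benzyloxy)-3-methoxyphenyl]prop-2-en-1-yl acetate
Product: 5 (1R)-1-[4-(benzyloxy)-3-methoxyphenyl]prop-2-en-1-ol
Conditions: K2CO3 (0.2 equiv), MeOH, 0 °C
Reagents that add atoms: none
Why: base-catalysed transesterification at the acyl carbon leaves the C–O bond of the stereocentre untouched, so the configuration is kept; the basic medium suppresses ionisation of the allylic benzylic acetate.

Step 4
Reactants: 5 (1R)-1-[4-(benzyloxy)-3-methoxyphenyl]prop-2-en-1-ol; 6 2,3-dibromoprop-1-ene
Product: 7 1-(benzyloxy)-4-{(1R)-1-[(2-bromoprop-2-en-1-yl)oxy]prop-2-en-1-yl}-2-methoxybenzene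
Conditions: NaH, THF–DMF, 0 °C to rt, Bu4NI (cat.)
Reagents that add atoms: none
Why: Williamson ether synthesis: the alkoxide displaces the allylic bromide of 6 (direct and allylic displacement give the same ether), the vinylic bromide is inert, and the bond formed is O1–C5. The stereocentre is a spectator.

Step 5
Reactants: 7 1-(benzyloxy)-4-{(1R)-1-[(2-bromoprop-2-en-1-yl)oxy]prop-2-en-1-yl}-2-methoxybenzene; 1 O-benzylvanillin
Product: 9 (1RS)-1-[4-(benzyloxy)-3-methoxyphenyl]-2-[({(1R)-1-[4-(benzyloxy)-3-methoxyphenyl]prop-2-en-1-yl}oxy)methyl]prop-2-en-1-ol (both carbinol epimers), via alkenylchromium dichloride 8 (not isolated)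
Conditions: CrCl2 (4 equiv), NiCl2 (2 mol%), DMF, rt; aq. work-up
Reagents that add atoms: none
Why: Nozaki–Hiyama–Kishi coupling: nickel-catalysed insertion into the alkenyl C–Br bond and transfer to chromium give 8, which adds only to the aldehyde and is too weakly basic to attack the doubly activated C2–H or to expel the allylic ether oxygen. The C4–C7' bond is formed; the new carbinol centre is not controlled and both epimers are taken on.

Step 6
Reactants: 9 the diene carbinol from step 5
Product: 10 (RS)-[4-(benzyloxy)-3-methoxyphenyl]{(5R)-5-[4-(benzyloxy)-3-methoxyphenyl]-2,5-dihydrofuran-3-yl}methanol (C2 R in lignan numbering; both C7' epimers)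
Conditions: second-generation Grubbs catalyst RuCl2(=CHPh)(PCy3)(H2IMes) (5 mol%), 1,4-benzoquinone (10 mol%), CH2Cl2 (0.01 M), 40 °C
Reagents that add atoms: none
Why: ring-closing metathesis of a monosubstituted with a 1,1-disubstituted alkene closes the five-membered ring with loss of ethene and gives the trisubstituted C3=C4 alkene; the ruthenium carbene tolerates the free allylic hydroxyl and benzoquinone suppresses hydride-induced double-bond migration. C2 is untouched.

Step 7
Reactants: 10 the dihydrofuranyl carbinol from step 6; 11 (bromomethyl)chlorodimethylsilane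
Product: 12 (bromomethyl){(RS)-[4-(benzyloxy)-3-methoxyphenyl][(5R)-5-[4-(benzyloxy)-3-methoxyphenyl]-2,5-dihydrofuran-3-yl]methoxy}dimethylsilane (both C7' epimers)
Conditions: Et3N (1.5 equiv), DMAP (5 mol%), CH2Cl2, 0 °C; filtered through Et3N-washed silica and used at once
Reagents that add atoms: none
Why: silylation of a secondary alcohol with a chlorosilane and amine base; the medium stays basic, so the allylic benzylic C–O bond does not ionise, and the hydrolytically labile silyl ether is not stored.

Step 8
Reactants: 12 the (bromomethyl)dimethylsilyl ether from step 7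
Product: 13 cis-fused tetrahydrofuran–1,2-oxasilinane: Si(CH3)2 bonded to C9H2 on C3 and to the oxygen on C7', C7' on C4, 4-(benzyloxy)-3-methoxyphenyl on C2 and on C7'; C2 R, C3 R, C4 S; C9 trans to the C2 aryl group; both C7' epimers
Conditions: Bu3SnH (1.3 equiv) and AIBN (0.1 equiv) added over 6 h by syringe pump, benzene (0.01 M), 80 °C
Reagents that add atoms: none
Why: the tin radical abstracts bromine from 12 and the α-silyl radical on C9 attacks the ring alkene; the closest known reaction type is the cyclisation of (bromomethyl)dimethylsilyl ethers of allylic alcohols substituted on the nearer alkene carbon, which close to six-membered siloxanes that are then oxidised to 1,4-diols. The one ring closed is the 1,2-oxasilinane (C9, Si, O, C7', C4, C3), formed 6-endo-trig by bonding of C9 to C3. The 5-exo closure would have to attack the fully substituted C4 and build a spiro quaternary centre, whereas attack at the CH carbon C3 gives a tertiary radical at C4, and the long Si–C and Si–O bonds let the chain reach the far carbon without strain. At C3 the dihydrofuran is nearly flat and the tether can swing to either face, so the face is chosen by the aryl group on the neighbouring C2: C9 should bond on the opposite face, giving the 2,3-trans relation. At C4 the tertiary radical is shielded on one face by the new C3–C9 bond and the siloxane bridge, so Bu3SnH should deliver hydrogen on the other, convex face; the six-membered ring is then cis-fused and C7' ends on the same face as C9. The step needs ring closure to outrun direct reduction of the primary radical, which slow addition and high dilution of the stannane secure. It needs no control at C7': in the 7'S epimer the carbinol hydrogen can lie in the ring plane beside C5H2 with the arene turned away from the tether, in the 7'R epimer the arene takes the in-plane position, and both lead to the same configuration at C2, C3 and C4.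

Step 9
Reactants: 13 the bicyclic siloxane from step 8
Product: 14 {(2R,3S,4S)-2-[4-(benzyloxy)-3-methoxyphenyl]-4-{(RS)-[4-(benzyloxy)-3-methoxyphenyl](hydroxy)methyl}oxolan-3-yl}methanol
Conditions: 30% aq. H2O2, KF, KHCO3, THF–MeOH (1:1), rt to 45 °C
Reagents that add atoms: hydrogen peroxide, OO
Why: Tamao oxidation: fluoride activates the alkoxysilane, hydroperoxide attacks silicon and C9 migrates from silicon to oxygen with retention, then the Si–O bonds are hydrolysed. C3 is not involved and the mildly basic medium leaves the benzylic ether and benzyl ethers alone.

Step 10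
Reactants: 14 the diol from step 9; 15 4-(benzyloxy)benzoyl chloride
Product: 16 {(2R,3S,4S)-2-[4-(benzyloxy)-3-methoxyphenyl]-4-{(RS)-[4-(benzyloxy)-3-methoxyphenyl](hydroxy)methyl}oxolan-3-yl}methyl 4-(benzyloxy)benzoate
Conditions: 2,4,6-collidine (2 equiv), CH2Cl2, −40 to 0 °C
Reagents that add atoms: none
Why: acylation with an aroyl chloride and a hindered pyridine base without a nucleophilic catalyst should take the primary C9 hydroxyl well ahead of the secondary benzylic C7' hydroxyl, which is flanked by an arene and the ring.

Step 11
Reactants: 16 the hydroxy ester from step 10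
Product: 17 {(2R,3S,4S)-2-[4-(benzyloxy)-3-methoxyphenyl]-4-[4-(benzyloxy)-3-methoxybenzyl]oxolan-3-yl}methyl 4-(benzyloxy)benzoate
Conditions: Et3SiH (5 equiv), BF3·OEt2 (1.5 equiv), CH2Cl2, −78 °C; quenched cold with Et3N, then aq. NaHCO3
Reagents that add atoms: none
Why: ionic hydrogenation of an electron-rich benzylic alcohol: the Lewis acid ionises the free hydroxyl and excess silane traps the C7' cation faster than it can lose a proton. At this temperature the ring C2–O1 ether should stay closed, as 2-aryl tetrahydrofurans are themselves made under these conditions; both C7' epimers converge on one compound.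

Step 12
Reactants: 17 the tribenzyl ether from step 11
Product: 18 agastinol, {(2R,3S,4S)-2-(4-hydroxy-3-methoxyphenyl)-4-[(4-hydroxy-3-methoxyphenyl)methyl]oxolan-3-yl}methyl 4-hydroxybenzoate
Conditions: H2 (1 atm), 10% Pd/C, EtOAc, rt, stopped when debenzylation is complete
Reagents that add atoms: none
Why: hydrogenolysis of aryl benzyl ethers over Pd/C in a neutral, non-protic solvent is much faster than cleavage of a ring benzylic ether, so the three phenols should be freed with C2–O1, the ester and all three stereocentres intact.

## Compound list

1 | O-benzylvanillin (4-(benzyloxy)-3-methoxybenzaldehyde) | COc1cc(C=O)ccc1OCc1ccccc1 | starting material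
2 | vinylmagnesium bromide | C=C[Mg]Br | starting material
3 | rac-1-[4-(benzyloxy)-3-methoxyphenyl]prop-2-en-1-ol | C=CC(O)c1ccc(OCc2ccccc2)c(OC)c1 | intermediate
4 | (1R)-1-[4-(benzyloxy)-3-methoxyphenyl]prop-2-en-1-yl acetate | C=C[C@@H](OC(C)=O)c1ccc(OCc2ccccc2)c(OC)c1 | intermediate
5 | (1R)-1-[4-(benzyloxy)-3-methoxyphenyl]prop-2-en-1-ol | C=C[C@@H](O)c1ccc(OCc2ccccc2)c(OC)c1 | intermediate
6 | 2,3-dibromoprop-1-ene | C=C(Br)CBr | starting material
7 | 1-(benzyloxy)-4-{(1R)-1-[(2-bromoprop-2-en-1-yl)oxy]prop-2-en-1-yl}-2-methoxybenzene | C=C[C@@H](OCC(Br)=C)c1ccc(OCc2ccccc2)c(OC)c1 | intermediate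
8 | alkenylchromium dichloride from 7 (chromium in place of bromine, not isolated) | C=C[C@@H](OCC(=C)[Cr](Cl)Cl)c1ccc(OCc2ccccc2)c(OC)c1 | intermediate
9 | (1RS)-1-[4-(benzyloxy)-3-methoxyphenyl]-2-[({(1R)-1-[4-(benzyloxy)-3-methoxyphenyl]prop-2-en-1-yl}oxy)methyl]prop-2-en-1-ol, both carbinol epimers | C=C[C@@H](OCC(=C)C(O)c1ccc(OCc2ccccc2)c(OC)c1)c1ccc(OCc2ccccc2)c(OC)c1 | intermediate
10 | (RS)-[4-(benzyloxy)-3-methoxyphenyl]{(5R)-5-[4-(benzyloxy)-3-methoxyphenyl]-2,5-dihydrofuran-3-yl}methanol, both C7' epimers | OC(c1ccc(OCc2ccccc2)c(OC)c1)C1=C[C@H](c2ccc(OCc3ccccc3)c(OC)c2)OC1 | intermediate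
11 | (bromomethyl)chlorodimethylsilane | C[Si](C)(Cl)CBr | starting material
12 | (bromomethyl)dimethylsilyl ether of 10, both C7' epimers | BrC[Si](C)(C)OC(c1ccc(OCc2ccccc2)c(OC)c1)C1=C[C@H](c2ccc(OCc3ccccc3)c(OC)c2)OC1 | intermediate
13 | cis-fused tetrahydrofuran–1,2-oxasilinane (C2 R, C3 R, C4 S; C9 on silicon; both C7' epimers) | C[Si]1(C)C[C@H]2[C@H](c3ccc(OCc4ccccc4)c(OC)c3)OC[C@H]2C(c2ccc(OCc3ccccc3)c(OC)c2)O1 | intermediate
14 | {(2R,3S,4S)-2-[4-(benzyloxy)-3-methoxyphenyl]-4-{(RS)-[4-(benzyloxy)-3-methoxyphenyl](hydroxy)methyl}oxolan-3-yl}methanol | OC[C@H]1[C@H](c2ccc(OCc3ccccc3)c(OC)c2)OC[C@H]1C(O)c1ccc(OCc2ccccc2)c(OC)c1 | intermediate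
15 | 4-(benzyloxy)benzoyl chloride | O=C(Cl)c1ccc(OCc2ccccc2)cc1 | starting material
16 | {(2R,3S,4S)-2-[4-(benzyloxy)-3-methoxyphenyl]-4-{(RS)-[4-(benzyloxy)-3-methoxyphenyl](hydroxy)methyl}oxolan-3-yl}methyl 4-(benzyloxy)benzoate | O=C(OC[C@H]1[C@H](c2ccc(OCc3ccccc3)c(OC)c2)OC[C@H]1C(O)c1ccc(OCc2ccccc2)c(OC)c1)c1ccc(OCc2ccccc2)cc1 | intermediate
17 | {(2R,3S,4S)-2-[4-(benzyloxy)-3-methoxyphenyl]-4-[4-(benzyloxy)-3-methoxybenzyl]oxolan-3-yl}methyl 4-(benzyloxy)benzoate | O=C(OC[C@H]1[C@H](c2ccc(OCc3ccccc3)c(OC)c2)OC[C@H]1Cc1ccc(OCc2ccccc2)c(OC)c1)c1ccc(OCc2ccccc2)cc1 | intermediate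
18 | agastinol | COc1cc(C[C@@H]2CO[C@@H](c3ccc(O)c(OC)c3)[C@@H]2COC(=O)c2ccc(O)cc2)ccc1O | target

## Step count and least certain steps

Total: 12 steps. Longest linear sequence: 12 steps (the route is linear; 1 enters twice).

Step 8 (key step). The most likely failures are hydrogen transfer to the primary α-silyl radical before it closes, and, for the 7'R epimer of 12, loss of face selectivity at C3 because its arene must lie in the ring plane against C5H2 or turn toward the tether. Hydrogen delivery to C4 from the tether side would erode the cis fusion. The fallback sets out from 10. Its two epimers are diastereomers and are separated by chromatography. The epimer expected to be better disposed, (S)-[4-(benzyloxy)-3-methoxyphenyl]{(5R)-5-[4-(benzyloxy)-3-methoxyphenyl]-2,5-dihydrofuran-3-yl}methanol F2, is silylated and cyclised alone. The other epimer is oxidised with MnO2 to [4-(benzyloxy)-3-methoxyphenyl]{(5R)-5-[4-(benzyloxy)-3-methoxyphenyl]-2,5-dihydrofuran-3-yl}methanone F1 and reduced back with NaBH4 and CeCl3 in MeOH to the epimer mixture for another pass. The sequence comes back to the route at 12 as a single epimer, so that C2 and C7' act in the same direction in the key step.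

Step 5. Insertion into the alkenyl C–Br bond may be slow, so that reductive coupling of 1 by divalent chromium or homocoupling of 7 competes. The fallback sets out from 1 and 5 and comes back at 9; it forms the C4–C7' bond before the ether. 1 and methyl acrylate with DABCO (Baylis–Hillman reaction) give racemic methyl 2-{[4-(benzyloxy)-3-methoxyphenyl](hydroxy)methyl}prop-2-enoate F3. TBSCl and imidazole give its tert-butyldimethylsilyl ether F4. Reduction with i-Bu2AlH gives 2-{[4-(benzyloxy)-3-methoxyphenyl](tert-butyldimethylsilyloxy)methyl}prop-2-en-1-ol F5. CBr4 and PPh3 give the allylic bromide {1-[4-(benzyloxy)-3-methoxyphenyl]-2-(bromomethyl)prop-2-en-1-yl}oxy(tert-butyl)dimethylsilane F6. The sodium alkoxide of 5 is alkylated with F6 to the silyl-protected diene ether F7, and Bu4NF removes the silyl group to return 9.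

Step 11. The ring C2–O1 bond may ionise alongside the C7' hydroxyl (ring opening, epimerisation at C2), or the C7' cation may lose the C4 proton and regain it from either face (epimerisation at C4). The fallback sets out from 16 and comes back at 17 by radical deoxygenation (Barton–McCombie). Phenyl chlorothionoformate, pyridine and DMAP give the O-phenyl thionocarbonate of the C7' hydroxyl of 16 F8, and Bu3SnH with AIBN in toluene at 90 °C reduces it to 17. A benzylic radical has no path to ring opening or to inversion at C4.

Step 12. Hydrogenolysis may continue from the benzyl ethers into the C2–O1 bond once the para phenol is free, opening the tetrahydrofuran reductively. The fallback sets out from 17 and arrives directly at 18 by Lewis-acid debenzylation with a cation scavenger: BCl3 and pentamethylbenzene in CH2Cl2 at −78 °C. It makes no new compound (F0).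

## Further compounds

F1 | step 8 | [4-(benzyloxy)-3-methoxyphenyl]{(5R)-5-[4-(benzyloxy)-3-methoxyphenyl]-2,5-dihydrofuran-3-yl}methanone | O=C(c1ccc(OCc2ccccc2)c(OC)c1)C1=C[C@H](c2ccc(OCc3ccccc3)c(OC)c2)OC1
F2 | step 8 | (S)-[4-(benzyloxy)-3-methoxyphenyl]{(5R)-5-[4-(benzyloxy)-3-methoxyphenyl]-2,5-dihydrofuran-3-yl}methanol | O[C@@H](c1ccc(OCc2ccccc2)c(OC)c1)C1=C[C@H](c2ccc(OCc3ccccc3)c(OC)c2)OC1
F3 | step 5 | methyl 2-{[4-(benzyloxy)-3-methoxyphenyl](hydroxy)methyl}prop-2-enoate (racemic) | C=C(C(=O)OC)C(O)c1ccc(OCc2ccccc2)c(OC)c1
F4 | step 5 | methyl 2-{[4-(benzyloxy)-3-methoxyphenyl](tert-butyldimethylsilyloxy)methyl}prop-2-enoate (racemic) | C=C(C(=O)OC)C(O[Si](C)(C)C(C)(C)C)c1ccc(OCc2ccccc2)c(OC)c1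
F5 | step 5 | 2-{[4-(benzyloxy)-3-methoxyphenyl](tert-butyldimethylsilyloxy)methyl}prop-2-en-1-ol (racemic) | C=C(CO)C(O[Si](C)(C)C(C)(C)C)c1ccc(OCc2ccccc2)c(OC)c1
F6 | step 5 | {1-[4-(benzyloxy)-3-methoxyphenyl]-2-(bromomethyl)prop-2-en-1-yl}oxy(tert-butyl)dimethylsilane (racemic) | C=C(CBr)C(O[Si](C)(C)C(C)(C)C)c1ccc(OCc2ccccc2)c(OC)c1
F7 | step 5 | tert-butyldimethylsilyl ether of 9 (both carbinol epimers) | C=C[C@@H](OCC(=C)C(O[Si](C)(C)C(C)(C)C)c1ccc(OCc2ccccc2)c(OC)c1)c1ccc(OCc2ccccc2)c(OC)c1
F8 | step 11 | O-phenyl thionocarbonate of the C7' hydroxyl of 16 (both C7' epimers) | O=C(OC[C@H]1[C@H](c2ccc(OCc3ccccc3)c(OC)c2)OC[C@H]1C(OC(=S)Oc1ccccc1)c1ccc(OCc2ccccc2)c(OC)c1)c1ccc(OCc2ccccc2)cc1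
F0 | step 12 | none | none
A1 | alternative 1 | (5S)-5-[(1S,2R,5S)-menthyloxy]furan-2(5H)-one | O=C1O[C@H](O[C@H]2C[C@@H](C)CC[C@@H]2C(C)C)C=C1
A2 | alternative 1 | 2-[4-(benzyloxy)-3-methoxyphenyl]-1,3-dithiane | COc1cc(C2SCCCS2)ccc1OCc1ccccc1
A3 | alternative 1 | trans,trans 3-{[4-(benzyloxy)-3-methoxyphenyl](hydroxy)methyl}-4-{2-[4-(benzyloxy)-3-methoxyphenyl]-1,3-dithian-2-yl}-5-(menthyloxy)dihydrofuran-2(3H)-one | O=C1O[C@H](O[C@H]2C[C@@H](C)CC[C@@H]2C(C)C)[C@@H](C3(c4ccc(OCc5ccccc5)c(OC)c4)SCCCS3)[C@@H]1[C@@H](O)c1ccc(OCc2ccccc2)c(OC)c1
A4 | alternative 2 | methoxymethyl ether of the anti homopropargylic alcohol: 4-[4-(benzyloxy)-3-methoxyphenyl]-2-[(methoxymethoxy)(3-methoxy-4-mesyloxyphenyl)methyl]but-3-yn-1-yl pivalate | COCO[C@@H](c1ccc(OS(C)(=O)=O)c(OC)c1)[C@@H](C#Cc1ccc(OCc2ccccc2)c(OC)c1)COC(=O)C(C)(C)C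
A5 | alternative 2 | (E)-4-{[4-(benzyloxy)-3-methoxyphenyl]chloromethylidene}-2-(3-methoxy-4-mesyloxyphenyl)-3-(pivaloyloxymethyl)tetrahydrofuran, 2,3-trans | Cl/C(c1ccc(OCc2ccccc2)c(OC)c1)=C1/CO[C@@H](c2ccc(OS(C)(=O)=O)c(OC)c2)[C@@H]1COC(=O)C(C)(C)C
A6 | alternative 3 | (5R)-5-[4-(benzyloxy)-3-methoxyphenyl]furan-2(5H)-one | O=C1O[C@@H](c2ccc(OCc3ccccc3)c(OC)c2)C=C1
A7 | alternative 3 | (E)-α-[4-(benzyloxy)-3-methoxybenzylidene]-γ-[4-(benzyloxy)-3-methoxyphenyl]-β-[(isopropoxydimethylsilyl)methyl]-γ-butyrolactone, β,γ-trans | O=C1O[C@@H](c2ccc(OCc3ccccc3)c(OC)c2)[C@H](C[Si](C)(C)OC(C)C)/C1=C\c1ccc(OCc2ccccc2)c(OC)c1
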